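**Retrosynthetic overview**

- The last step frees the 4'-hydroxyl from its acetate; the (2S)-flavanone skeleton is complete before that.
- The key disconnection is the C4–C4a aryl ketone bond: an intramolecular Friedel–Crafts acylation of a (3S)-3-aryl-3-aryloxypropanoic acid closes the pyranone ring (ring C). This is the only ring made; rings A and B are bought.
- The strategy rests on ring A, which in the open precursor is a 3,4,5-trimethoxyphenoxy group held through O1. Its two ortho C–H carbons (the future C4a and C8) are equivalent, so acylation at either gives only the 5,6,7-trimethoxy pattern, and the preset C2 stereocentre is carried through unchanged.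
- The acid carbon C4 comes from oxidative cleavage of a terminal alkene. The C2–O1 ether comes from Mitsunobu inversion of an (R)-homoallylic alcohol with 3,4,5-trimethoxyphenol. The C2–C3 bond and the C2 stereocentre come from catalytic asymmetric allylboration of vanillin acetate.
- A homoallyl group is used as the masked acid rather than an ester, because a β-hydroxy ester would tend to dehydrate to the cinnamate under Mitsunobu conditions and an ester would later need basic cleavage.

Key step: step 5

Remark on the chemistry: the 4'-hydroxyl is kept as its acetate to the last step, because a free para-hydroxyl would open a quinone-methide path for ionisation at C2. Every step therefore avoids hydroxide and alkoxide bases.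

**Route**

Step 1
Reactants: 1 vanillin acetate (4-formyl-2-methoxyphenyl acetate); 2 allylboronic acid pinacol ester (2-allyl-4,4,5,5-tetramethyl-1,3,2-dioxaborolane)
Product: 4 4-[(1R)-1-hydroxybut-3-en-1-yl]-2-methoxyphenyl acetate, via pinacol borate ester 3 (not isolated)
Conditions: (R)-TRIP phosphoric acid (5 mol%), toluene, −30 °C; then pH 7 aqueous work-up
Reagents that add atoms: none
Why: Chiral phosphoric acid-catalysed allylboration of an aromatic aldehyde through a closed chair (Zimmerman–Traxler) transition state, in which the (R)-acid, hydrogen-bonded to a boronate oxygen and to the formyl C–H, should expose the Re face and set the future C2 as the (R)-carbinol (sense and ee to be confirmed by chiral HPLC before going on), while the neutral medium leaves the aryl acetate alone.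

Step 2
Reactants: 4 4-[(1R)-1-hydroxybut-3-en-1-yl]-2-methoxyphenyl acetate; 5 3,4,5-trimethoxyphenol
Product: 7 2-methoxy-4-[(1S)-1-(3,4,5-trimethoxyphenoxy)but-3-en-1-yl]phenyl acetate, via alkoxyphosphonium aryloxide 6 (not isolated)
Conditions: PPh3, DIAD, toluene, 0 °C → rt
Reagents that add atoms: none
Why: Mitsunobu etherification, in which the aryloxide (phenol pKa about 10, no ortho substituent) displaces triphenylphosphine oxide from the alkoxyphosphonium ion by SN2 with inversion, (R) to (S); the acetoxy group para to the carbinol disfavours SN1 leakage, and the allylic CH2 is not acidic enough for ready elimination.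

Step 3
Reactants: 7 2-methoxy-4-[(1S)-1-(3,4,5-trimethoxyphenoxy)but-3-en-1-yl]phenyl acetate
Product: 9 2-methoxy-4-[(1S)-3-oxo-1-(3,4,5-trimethoxyphenoxy)propyl]phenyl acetate, via vicinal diol 8 (not isolated)
Conditions: OsO4 (2 mol%), NaIO4 (4 equiv), 2,6-lutidine, dioxane–H2O 3:1, rt; crude aldehyde used at once
Reagents that add atoms: osmium tetroxide, O=[Os](=O)(=O)=O (delivers the oxygen, catalytic); sodium periodate, [Na+].[O-]I(=O)(=O)=O (terminal oxidant that restores it)
Why: Lemieux–Johnson oxidative cleavage, in which the monosubstituted alkene is the only site that osmium tetroxide dihydroxylates and periodate cleaves the diol to the aldehyde with loss of formaldehyde, while neither reagent should touch the oxygenated arenes, the aryl acetate or the C2 stereocentre.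

Step 4
Reactants: 9 2-methoxy-4-[(1S)-3-oxo-1-(3,4,5-trimethoxyphenoxy)propyl]phenyl acetate
Product: 10 (3S)-3-(4-acetoxy-3-methoxyphenyl)-3-(3,4,5-trimethoxyphenoxy)propanoic acid
Conditions: NaClO2, NaH2PO4, 2-methyl-2-butene (large excess), t-BuOH–H2O, 0 °C → rt
Reagents that add atoms: sodium chlorite, [Na+].[O-]Cl=O
Why: Pinnick oxidation, in which chlorous acid adds to the aldehyde and fragments to the acid at pH 3–4, where neither β-elimination of the aryloxide nor acetate hydrolysis is expected, and the alkene scavenger removes hypochlorous acid before it can chlorinate the electron-rich ring.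

Step 5
Reactants: 10 (3S)-3-(4-acetoxy-3-methoxyphenyl)-3-(3,4,5-trimethoxyphenoxy)propanoic acid
Product: 12 (2S)-4'-O-acetylagecorynin E (4-[(2S)-5,6,7-trimethoxy-4-oxo-3,4-dihydro-2H-chromen-2-yl]-2-methoxyphenyl acetate), via mixed trifluoroacetic anhydride 11 (not isolated)
Conditions: TFAA (3 equiv), CH2Cl2, 0 °C → rt
Reagents that add atoms: none
Why: Trifluoroacetic anhydride turns the acid into the mixed anhydride 11, an acylium equivalent that attacks an ortho carbon of the 3,4,5-trimethoxyphenoxy ring, and loss of the proton from the σ-complex gives the aryl ketone; this is the intramolecular Friedel–Crafts acylation by which 3-aryloxypropanoic acids are closed to chroman-4-ones. The pyranone ring closes by 6-exo-trig attack of the arene carbon on the acyl carbon, which forms the C4–C4a bond. No stereocentre is created, and C2 keeps its (S) configuration because none of its four bonds is broken. The two ortho carbons of the phenoxy ring are interchanged by rotation about the O1–C8a bond, so only the 5,6,7-trimethoxy pattern can form, and the reacting carbon, with oxygen donors at both ortho positions and the para position, should far outrun the acetoxy-guaiacyl ring (five-membered indanone closure). The selectivity the step does need is acylation ahead of acid-induced ionisation of the benzylic C2–O bond; the nucleophilicity of the ring allows TFAA alone, without a Lewis or strong Brønsted acid (which also spares the peri 5-OMe), and the 4'-acetate withholds the para donor that would stabilise a C2 cation.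

Step 6
Reactants: 12 (2S)-4'-O-acetylagecorynin E
Product: 13 agecorynin E ((2S)-2-(4-hydroxy-3-methoxyphenyl)-5,6,7-trimethoxy-2,3-dihydro-4H-chromen-4-one)
Conditions: NH4OAc (10 equiv), MeOH–H2O 4:1, rt
Reagents that add atoms: none
Why: Chemoselective aminolysis of the aryl acetate (an activated ester) by the small equilibrium amount of ammonia at about pH 7, where the 4'-phenol stays protonated so that the retro-oxa-Michael/quinone-methide ring opening that would racemise C2 is not triggered, and the methyl ethers and the ketone are inert.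

**Compound list**

1 | vanillin acetate (4-formyl-2-methoxyphenyl acetate) | COc1cc(C=O)ccc1OC(C)=O | starting material
2 | allylboronic acid pinacol ester | C=CCB1OC(C)(C)C(C)(C)O1 | starting material
3 | 2-methoxy-4-[(1R)-1-[(4,4,5,5-tetramethyl-1,3,2-dioxaborolan-2-yl)oxy]but-3-en-1-yl]phenyl acetate (borate ester, not isolated) | C=CC[C@@H](OB1OC(C)(C)C(C)(C)O1)c1ccc(OC(C)=O)c(OC)c1 | intermediate
4 | 4-[(1R)-1-hydroxybut-3-en-1-yl]-2-methoxyphenyl acetate | C=CC[C@@H](O)c1ccc(OC(C)=O)c(OC)c1 | intermediate
5 | 3,4,5-trimethoxyphenol | COc1cc(O)cc(OC)c1OC | starting material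
6 | {[(1R)-1-(4-acetoxy-3-methoxyphenyl)but-3-en-1-yl]oxy}triphenylphosphonium 3,4,5-trimethoxyphenoxide (not isolated) | C=CC[C@@H](O[P+](c1ccccc1)(c1ccccc1)c1ccccc1)c1ccc(OC(C)=O)c(OC)c1.[O-]c1cc(OC)c(OC)c(OC)c1 | intermediate
7 | 2-methoxy-4-[(1S)-1-(3,4,5-trimethoxyphenoxy)but-3-en-1-yl]phenyl acetate | C=CC[C@H](Oc1cc(OC)c(OC)c(OC)c1)c1ccc(OC(C)=O)c(OC)c1 | intermediate
8 | 4-[(1S)-3,4-dihydroxy-1-(3,4,5-trimethoxyphenoxy)butyl]-2-methoxyphenyl acetate (both C3 epimers, not isolated) | OCC(O)C[C@H](Oc1cc(OC)c(OC)c(OC)c1)c1ccc(OC(C)=O)c(OC)c1 | intermediate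
9 | 2-methoxy-4-[(1S)-3-oxo-1-(3,4,5-trimethoxyphenoxy)propyl]phenyl acetate | O=CC[C@H](Oc1cc(OC)c(OC)c(OC)c1)c1ccc(OC(C)=O)c(OC)c1 | intermediate
10 | (3S)-3-(4-acetoxy-3-methoxyphenyl)-3-(3,4,5-trimethoxyphenoxy)propanoic acid | OC(=O)C[C@H](Oc1cc(OC)c(OC)c(OC)c1)c1ccc(OC(C)=O)c(OC)c1 | intermediate
11 | (3S)-3-(4-acetoxy-3-methoxyphenyl)-3-(3,4,5-trimethoxyphenoxy)propanoic trifluoroacetic anhydride (not isolated) | O=C(OC(=O)C(F)(F)F)C[C@H](Oc1cc(OC)c(OC)c(OC)c1)c1ccc(OC(C)=O)c(OC)c1 | intermediate
12 | (2S)-4'-O-acetylagecorynin E | COc1cc([C@@H]2CC(=O)c3c(cc(OC)c(OC)c3OC)O2)ccc1OC(C)=O | intermediate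
13 | agecorynin E | COc1cc([C@@H]2CC(=O)c3c(cc(OC)c(OC)c3OC)O2)ccc1O | target

**Totals**

Total step count: 6. Longest linear sequence: 6 steps (1 to 13).

**Steps most likely to fail**

Step 5 (key step). Acid-induced ionisation of the benzylic C2–O bond may compete with acylation. That would erode the ee, move the benzylic carbon onto a ring carbon, or eliminate to the cinnamic acid; the anhydride may also trifluoroacetylate the ring. The fallback closes the same C4–C4a bond under neutral conditions by known chemistry. It sets out from 5 and 4 and comes back at 12.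
- Phenol 5 is iodinated (NIS, MeCN, 0 °C) to 2-iodo-3,4,5-trimethoxyphenol F1.
- Mitsunobu coupling of F1 with 4 (PPh3, DIAD, toluene) passes through {[(1R)-1-(4-acetoxy-3-methoxyphenyl)but-3-en-1-yl]oxy}triphenylphosphonium 2-iodo-3,4,5-trimethoxyphenoxide F2 and should give 4-[(1S)-1-(2-iodo-3,4,5-trimethoxyphenoxy)but-3-en-1-yl]-2-methoxyphenyl acetate F3.
- Lemieux–Johnson cleavage as in step 3 passes through 4-[(1S)-3,4-dihydroxy-1-(2-iodo-3,4,5-trimethoxyphenoxy)butyl]-2-methoxyphenyl acetate F4 and gives 4-[(1S)-1-(2-iodo-3,4,5-trimethoxyphenoxy)-3-oxopropyl]-2-methoxyphenyl acetate F5.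
- Intramolecular Nozaki–Hiyama–Kishi addition (CrCl2, cat. NiCl2, DMF, rt) then gives 4-[(2S)-4-hydroxy-5,6,7-trimethoxy-3,4-dihydro-2H-chromen-2-yl]-2-methoxyphenyl acetate F6 as a mixture of C4 epimers.
- Dess–Martin oxidation (NaHCO3-buffered, CH2Cl2) converts F6 into 12.

Step 2. SN1 leakage at the benzylic carbon (loss of ee), elimination to the aryl butadiene, or acetyl transfer from the aryl acetate to the aryloxide may lower the yield or the optical purity. The fallback forms the aryl–O bond instead of the alkyl–O bond, so the carbinol configuration is retained. It sets out from 1 and 2 and comes back at 7.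
- Step 1 is run with (S)-TRIP phosphoric acid; it passes through 2-methoxy-4-[(1S)-1-[(4,4,5,5-tetramethyl-1,3,2-dioxaborolan-2-yl)oxy]but-3-en-1-yl]phenyl acetate F7 and gives 4-[(1S)-1-hydroxybut-3-en-1-yl]-2-methoxyphenyl acetate F8.
- Copper-catalysed oxidative O-arylation of F8 (Chan–Lam type: purchased potassium (3,4,5-trimethoxyphenyl)trifluoroborate, cat. Cu(OAc)2·H2O, DMAP, 4 Å MS, O2, CH2Cl2, rt) should then give 7 without touching the stereocentre.

Step 3. The β-aryloxy aldehyde may lose the aryloxide by β-elimination (E1cB under lutidine or on silica), or over-oxidation may occur while the aldehyde accumulates. The fallback sets out from 7 and comes back at 10: one-pot osmium-catalysed oxidative cleavage with Oxone (cat. OsO4, Oxone, DMF, rt) takes the terminal alkene straight to the carboxylic acid. Aldehyde 9 is oxidised in the acidic medium as it forms and is never isolated, so this fallback makes no compound outside the list, F0.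

**Further compounds**

F1 | step 5 | 2-iodo-3,4,5-trimethoxyphenol | COc1cc(O)c(I)c(OC)c1OC
F2 | step 5 | {[(1R)-1-(4-acetoxy-3-methoxyphenyl)but-3-en-1-yl]oxy}triphenylphosphonium 2-iodo-3,4,5-trimethoxyphenoxide (not isolated) | C=CC[C@@H](O[P+](c1ccccc1)(c1ccccc1)c1ccccc1)c1ccc(OC(C)=O)c(OC)c1.[O-]c1cc(OC)c(OC)c(OC)c1I
F3 | step 5 | 4-[(1S)-1-(2-iodo-3,4,5-trimethoxyphenoxy)but-3-en-1-yl]-2-methoxyphenyl acetate | C=CC[C@H](Oc1cc(OC)c(OC)c(OC)c1I)c1ccc(OC(C)=O)c(OC)c1
F4 | step 5 | 4-[(1S)-3,4-dihydroxy-1-(2-iodo-3,4,5-trimethoxyphenoxy)butyl]-2-methoxyphenyl acetate (both C3 epimers, not isolated) | OCC(O)C[C@H](Oc1cc(OC)c(OC)c(OC)c1I)c1ccc(OC(C)=O)c(OC)c1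
F5 | step 5 | 4-[(1S)-1-(2-iodo-3,4,5-trimethoxyphenoxy)-3-oxopropyl]-2-methoxyphenyl acetate | O=CC[C@H](Oc1cc(OC)c(OC)c(OC)c1I)c1ccc(OC(C)=O)c(OC)c1
F6 | step 5 | 4-[(2S)-4-hydroxy-5,6,7-trimethoxy-3,4-dihydro-2H-chromen-2-yl]-2-methoxyphenyl acetate (C4 epimers) | COc1cc([C@@H]2CC(O)c3c(cc(OC)c(OC)c3OC)O2)ccc1OC(C)=O
F7 | step 2 | 2-methoxy-4-[(1S)-1-[(4,4,5,5-tetramethyl-1,3,2-dioxaborolan-2-yl)oxy]but-3-en-1-yl]phenyl acetate (not isolated) | C=CC[C@H](OB1OC(C)(C)C(C)(C)O1)c1ccc(OC(C)=O)c(OC)c1
F8 | step 2 | 4-[(1S)-1-hydroxybut-3-en-1-yl]-2-methoxyphenyl acetate | C=CC[C@H](O)c1ccc(OC(C)=O)c(OC)c1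
F0 | step 3 | none | none
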